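# Proposed synthesis of CNP0156752.1 by late-stage enzymatic hydration of 3'-geranylisoliquiritigenin

Atom labels: ring A is the resorcinol-derived ring (C1'–C6', ketone on C1'), ring B is the 4-hydroxyphenyl ring, and the side chain is C1''–C8'' (C1'' on C3', carbinol at C3''). "Geranyl" means (2E)-3,7-dimethylocta-2,6-dien-1-yl.

## The problem

The target 15 is an open-chain 2',4,4'-trihydroxychalcone. Rings A and B are joined only by the C(=O)–Cα=Cβ enone, and ring A carries a ten-carbon chain at C3', in the crowded position between its two hydroxyls. No ring has to be closed, so the work lies in placing four contiguous substituents on ring A and in building the chain C1''–C8''. The only stereocentre is the tertiary carbinol C3'' (R). Its two larger arms, the 2-arylethyl arm (C2''–C1''–ring A) and the homoprenyl arm (C4''–C7''), both begin with CH2–CH2 and differ only at the third atom, and no other stereocentre exists to control it. The fragile parts are the 2'-hydroxychalcone (flavanone closure under acid or base, conjugate addition, light-induced E/Z isomerisation), the C6''=C7'' alkene, and the carbinol itself, which under acid ionises to a tertiary cation that the 2'- or 4'-hydroxyl traps as a chroman. Hydrogenolytic deprotection is excluded by the alkenes. The feature that invites a short route is that C3''–OH together with the CH2 at C2'' is the Markovnikov water adduct of a C2''=C3'' alkene. Removing water gives the achiral 3'-geranylisoliquiritigenin 14, and this alkene is the one allylic to the ortho-hydroxylated ring A, the arrangement on which prenylarene hydratases act. Because the alkene geometry disappears on hydration, the configuration at C3'' depends only on which face of C3'' meets water.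

## Retrosynthesis

**C3''–O (and C2''–H): 15 ⇒ 14.** This cut removes the stereocentre and the only acid-labile alcohol in one move and leaves an achiral natural chalcone with no protecting groups. The neighbouring cuts (C3'–C1'' or C2''–C3'') keep the carbinol inside a fragment, which then needs a silyl group and must survive the later removal of the phenol protecting groups. The forward reaction must add water to the proximal alkene only, to the Re face of C3'', without chroman closure and without touching the enone. No small-molecule reagent does this, so the step is assigned to an engineered hydratase.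

**Three aryl O–CH2OMe bonds and Cα=Cβ: 14 ⇒ 13 ⇒ 9 + 11.** The enone is the standard chalcone disconnection into acetophenone 9 and aldehyde 11. Masking all three phenols as methoxymethyl ethers keeps phenoxides from deactivating either partner and blocks flavanone closure during the basic condensation. The forward reactions are a condensation that gives the (E)-enone through aldol 12, and an acetal cleavage mild enough to spare the geranyl alkenes.

**C1'–C(acyl): 9 ⇒ 6.** The acetyl group is introduced last on ring A, by lithiation of 6 ortho to an OMOM group (aryllithium 7) and acylation through the chelated adduct 8. Friedel–Crafts acylation would not tolerate the alkenes or the acetals, and starting from a preformed dihydroxyacetophenone would make the later C-alkylation unselective. The forward step needs ring metalation to outrun deprotonation of the C1'' methylene.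

**C3'–C1'': 6 ⇒ 2 + 3.** The position between the two OMOM groups of 2 is the most acidic on the ring, so lithiation there (4), transmetalation to copper (5) and substitution on geranyl bromide 3 put the chain exactly where it is needed. The forward step must attack the primary carbon of 3 and keep its (E)-alkene.

**O–CH2OMe: 2 ⇒ 1 and 11 ⇒ 10.** Both ethers come from commercial phenols, resorcinol 1 and 4-hydroxybenzaldehyde 10, by O-alkylation.

## Roads not taken

**Alternative 1:** The cut runs through ring A itself (C5'–C6' and C1'–C2').
- Forward key step: the 1-methoxy-1,3-bis(trimethylsilyloxy)diene A1, which carries the (R)-configured silyl-protected side chain at C2, would add to the terminal alkyne of enynone A2. The diene CH2 terminus bonds to the β-alkyne carbon and the ketene acetal carbon to the α-carbon. Loss of methanol and the trimethylsilyl groups aromatises the adduct to A3 with both ring A phenols free.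
- Merits: the substitution pattern of ring A follows from the polarity of the two partners, with no directed metalation and no protecting groups on ring A. The stereocentre would come from the chiral pool, which is more certain than the enzyme of the chosen plan.
- Weak points: ring A is simply resorcinol, which can be bought. The route spends roughly a dozen steps on the chain iodide, the β-keto ester precursor of A1, the diene and A2. A2 is a cross-conjugated enynone that offers the silyl ketene acetal two Michael acceptor sites. The acid or fluoride needed for aromatisation and final desilylation meets a tertiary silyl ether beside a free phenol.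
- Comparison: against the secure stereochemistry of this road, the chosen plan sets about half the number of steps, a purchased ring A, and no operation at all after the carbinol exists.

**Alternative 2:** The cut is C2''–C3''.
- Forward key step: (R)-sulcatyl 2,4,6-triisopropylbenzoate A4 would be lithiated next to oxygen with s-BuLi/TMEDA and trapped by the neopentyl glycol boronic ester A5 of the 2-arylethyl fragment. The ate complex would undergo a 1,2-shift of the arylethyl group with loss of the benzoate to give tertiary boronic ester A6. A6 is (S) by the sequence rule only because boron ranks lowest; oxidation with retention gives the (R) carbinol.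
- Merits: the reaction class is stereospecific and makes the C–C bond and the stereocentre together from two halves of similar size. It is more predictable than an enzyme that still has to be evolved.
- Weak points: an unactivated secondary dialkyl benzoate is the hardest substrate of this class to deprotonate. The parent alcohol of A4 must be of high enantiomeric purity. After A6 about five operations remain (oxidation, handling of the free alcohol, C4 acetylation, condensation, acid deprotection), and the last exposes the finished carbinol to acid beside a phenol.
- Comparison: the chosen plan is about three steps shorter, avoids a cryogenic stoichiometric carbenoid at the stereo-defining stage, and forms the carbinol only after all acid treatment is over.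

**Alternative 3:** The cut is the aryl–alkyl bond C3'–C1''.
- Forward key step: O-triethylsilyl-(R)-linalool A7 would be hydroborated at its vinyl group with 9-BBN-H to the B-alkyl borane A8. A8 would be coupled with the fully assembled 3'-iodochalcone A9 under Pd(dppf)Cl2, AsPh3 and aqueous Cs2CO3 (B-alkyl Suzuki–Miyaura) to give the protected target A10.
- Merits: the stereocentre is bought, the route is convergent, every reaction belongs to a known class, and the step count (about seven) equals that of the chosen plan. In reliability this road is better than the chosen one.
- Weak points: the iodide of A9 is flanked by two OMOM groups, so oxidative addition and transmetalation are slow and β-hydride elimination gains time. The enone of A9 is exposed to borane and base. Final acid removal of three MOM groups and a tertiary silyl ether puts the carbinol beside a free phenol. Enantiomeric purity is capped by that of the purchased terpene alcohol behind A7.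
- Comparison: the chosen plan never protects the carbinol, finishes all acid chemistry before the carbinol exists, sets enantiopurity by a catalyst, and ends with a metal-free water addition that could serve analogues. A variant of this road, with the coupling moved to a simple aryl iodide, is kept as the fallback for step 7.

Key step: step 7

## Remarks on the chemistry

- Conjugate bases formed by simple proton transfer (phenoxides, the enolate of 9) are not numbered. Organometallic species made in a separate operation, the chelated tetrahedral adduct and the aldol are numbered.
- The enzyme is a catalyst produced by fermentation and is not counted as a step.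
- 2,4-Dihydroxyacetophenone and (R)-linalool, used only in fallbacks, are purchased.

## Route

**Step 1**
Reactants: 1 resorcinol
Product: 2 1,3-bis(methoxymethoxy)benzene
Conditions: NaH, MOMCl, DMF, 0 °C → rt
Reagents that add atoms: chloromethyl methyl ether (MOMCl), `COCCl`
Why: Double Williamson-type O-alkylation of the resorcinol dianion with a reactive α-chloro ether should be clean; the MOM groups direct both later lithiations and withstand alkyllithiums and hydroxide.

**Step 2**
Reactants: 2 1,3-bis(methoxymethoxy)benzene; 3 geranyl bromide
Product: 6 2-geranyl-1,3-bis(methoxymethoxy)benzene, via 2,6-bis(methoxymethoxy)phenyllithium 4 (not isolated), via 2,6-bis(methoxymethoxy)phenylcopper 5 (not isolated)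
Conditions: n-BuLi, THF, 0 °C → rt; CuI, −30 °C; 3, −30 °C → rt
Reagents that add atoms: none
Why: Directed ortho-metalation at C2, the hydrogen flanked and coordinated by two OMOM groups, should give 4 regioselectively; transmetalation to arylcopper 5 lowers basicity and directs substitution to the unhindered primary carbon of the allylic bromide (SN2 rather than SN2′), so the (E)-alkene of 3 should be carried over unchanged.

**Step 3**
Reactants: 6 2-geranyl-1,3-bis(methoxymethoxy)benzene
Product: 9 1-[3-geranyl-2,4-bis(methoxymethoxy)phenyl]ethanone, via 3-geranyl-2,4-bis(methoxymethoxy)phenyllithium 7 (not isolated), via lithium N-methoxy-N-methylhemiaminal alkoxide 8 (not isolated)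
Conditions: n-BuLi, TMEDA, THF, −20 → 0 °C; MeC(O)N(OMe)Me, −78 → 0 °C; H2O
Reagents that add atoms: N-methoxy-N-methylacetamide, `CC(=O)N(C)OC`
Why: A second directed ortho-metalation at C4, the only remaining site ortho to an OMOM group, gives 7, and Weinreb ketone synthesis stops at the chelated adduct 8, which releases the ketone only on quench, so over-addition should not occur. The C1'' methylene is allylic, but its two ortho substituents twist it out of benzylic conjugation, which should keep lateral deprotonation slow.

**Step 4**
Reactants: 10 4-hydroxybenzaldehyde
Product: 11 4-(methoxymethoxy)benzaldehyde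
Conditions: MOMCl, K2CO3, acetone, rt → 50 °C
Reagents that add atoms: chloromethyl methyl ether (MOMCl), `COCCl`
Why: Williamson-type O-alkylation of the phenoxide; the ether keeps a phenoxide from deactivating the aldehyde in the condensation and leaves together with the other two MOM groups.

**Step 5**
Reactants: 9 1-[3-geranyl-2,4-bis(methoxymethoxy)phenyl]ethanone; 11 4-(methoxymethoxy)benzaldehyde
Product: 13 (E)-1-[3-geranyl-2,4-bis(methoxymethoxy)phenyl]-3-[4-(methoxymethoxy)phenyl]prop-2-en-1-one, via β-hydroxy ketone 12 (not isolated)
Conditions: KOH, EtOH/H2O, rt
Reagents that add atoms: none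
Why: Claisen–Schmidt condensation: the enolate of 9 adds to non-enolisable 11 and aldol 12 dehydrates by E1cB to the conjugated, thermodynamically preferred (E)-enone. MOM ethers and the geranyl chain are inert to ethanolic hydroxide, and with every phenol masked flavanone closure cannot occur.

**Step 6**
Reactants: 13 (E)-1-[3-geranyl-2,4-bis(methoxymethoxy)phenyl]-3-[4-(methoxymethoxy)phenyl]prop-2-en-1-one
Product: 14 3'-geranylisoliquiritigenin (xanthoangelol; (E)-1-[3-geranyl-2,4-dihydroxyphenyl]-3-(4-hydroxyphenyl)prop-2-en-1-one)
Conditions: 3 M aq HCl, MeOH, rt → 40 °C, stopped at full conversion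
Reagents that add atoms: none
Why: Acid-catalysed acetal methanolysis; the 2'-OMOM group, assisted by the neighbouring carbonyl, leaves first and the other two follow under conditions of the kind used for prenylated chalcones. These should stay below the threshold for protonating the trisubstituted alkenes (chroman formation) and for chalcone–flavanone isomerisation.

**Step 7**
Reactants: 14 3'-geranylisoliquiritigenin
Product: 15 (E)-1-{2,4-dihydroxy-3-[(3R)-3-hydroxy-3,7-dimethyloct-6-en-1-yl]phenyl}-3-(4-hydroxyphenyl)prop-2-en-1-one (the target)
Conditions: engineered kievitone-hydratase-type hydro-lyase (cell-free preparation), citrate–phosphate buffer pH 6.0, 10% v/v DMSO, 28 °C, dark; EtOAc extraction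
Reagents that add atoms: water, `O`
Why: Proposed new method: a hydro-lyase of the kievitone hydratase type, which needs no redox cofactor, is asked to accept a geranyl in place of a dimethylallyl side chain and to add water enantioselectively, which has not been shown; the closest known reaction is the hydration of the dimethylallyl group of kievitone, phaseollidin and related ortho-hydroxy prenylated flavonoids by their hydratases, where no stereocentre arises. Mechanistically an active-site acid protonates C2'' of the proximal alkene, positive charge builds at the tertiary C3'', and an enzyme-bound water molecule collapses onto it to form the C3''–O bond; this is a Markovnikov addition and closes no ring. The new C3'' stereocentre is controlled by the enzyme alone: with ring A and its two hydroxyls anchored beside the catalytic acid and the homoprenyl tail lodged in an enlarged hydrophobic channel, only the Re face of C3'' (the face from which C2'', C4'' and the methyl group run clockwise) faces the bound water, which gives (R). Three selectivities are needed. Site selectivity for C2''=C3'' over C6''=C7'' follows from recognition of the ortho-hydroxyaryl–CH2–CH=C motif, which only the proximal alkene offers. Facial selectivity rests on the fixed (E)-geometry of 14 together with the tail channel, to be created by structure-guided saturation mutagenesis of the wild-type parents and screening by LC–MS for the water adduct and by chiral HPLC. Chroman closure is suppressed because the phenolic oxygens are held in hydrogen bonds away from C3'' and water is the nearest nucleophile, while pH 6 and ambient temperature spare the enone and prevent flavanone formation. Since hydration of a trisubstituted alkene is close to thermoneutral, the reaction is run in dilute aqueous medium with a cosolvent for the poorly soluble substrate and the product is extracted once conversion levels off.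

## Compound list

```
1 | resorcinol (benzene-1,3-diol) | Oc1cccc(O)c1 | starting material
2 | 1,3-bis(methoxymethoxy)benzene | COCOc1cccc(OCOC)c1 | intermediate
3 | geranyl bromide, (2E)-1-bromo-3,7-dimethylocta-2,6-diene | CC(C)=CCC/C(C)=C/CBr | starting material
4 | 2,6-bis(methoxymethoxy)phenyllithium (formed in situ) | [Li]c1c(OCOC)cccc1OCOC | intermediate
5 | 2,6-bis(methoxymethoxy)phenylcopper (formed in situ) | [Cu]c1c(OCOC)cccc1OCOC | intermediate
6 | 2-geranyl-1,3-bis(methoxymethoxy)benzene | CC(C)=CCC/C(C)=C/Cc1c(OCOC)cccc1OCOC | intermediate
7 | 3-geranyl-2,4-bis(methoxymethoxy)phenyllithium (formed in situ) | CC(C)=CCC/C(C)=C/Cc1c(OCOC)ccc([Li])c1OCOC | intermediate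
8 | lithium 1-[3-geranyl-2,4-bis(methoxymethoxy)phenyl]-1-[methoxy(methyl)amino]ethanolate, racemic (formed in situ) | CC(C)=CCC/C(C)=C/Cc1c(OCOC)ccc(C(C)(O[Li])N(C)OC)c1OCOC | intermediate
9 | 1-[3-geranyl-2,4-bis(methoxymethoxy)phenyl]ethanone | CC(C)=CCC/C(C)=C/Cc1c(OCOC)ccc(C(C)=O)c1OCOC | intermediate
10 | 4-hydroxybenzaldehyde | O=Cc1ccc(O)cc1 | starting material
11 | 4-(methoxymethoxy)benzaldehyde | COCOc1ccc(C=O)cc1 | intermediate
12 | 1-[3-geranyl-2,4-bis(methoxymethoxy)phenyl]-3-hydroxy-3-[4-(methoxymethoxy)phenyl]propan-1-one, racemic (formed in situ) | CC(C)=CCC/C(C)=C/Cc1c(OCOC)ccc(C(=O)CC(O)c2ccc(OCOC)cc2)c1OCOC | intermediate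
13 | (E)-1-[3-geranyl-2,4-bis(methoxymethoxy)phenyl]-3-[4-(methoxymethoxy)phenyl]prop-2-en-1-one | CC(C)=CCC/C(C)=C/Cc1c(OCOC)ccc(C(=O)/C=C/c2ccc(OCOC)cc2)c1OCOC | intermediate
14 | 3'-geranylisoliquiritigenin (xanthoangelol), (E)-1-[3-geranyl-2,4-dihydroxyphenyl]-3-(4-hydroxyphenyl)prop-2-en-1-one | CC(C)=CCC/C(C)=C/Cc1c(O)ccc(C(=O)/C=C/c2ccc(O)cc2)c1O | intermediate
15 | (E)-1-{2,4-dihydroxy-3-[(3R)-3-hydroxy-3,7-dimethyloct-6-en-1-yl]phenyl}-3-(4-hydroxyphenyl)prop-2-en-1-one | CC(C)=CCC[C@@](C)(O)CCc1c(O)ccc(C(=O)/C=C/c2ccc(O)cc2)c1O | target
```

## Step count and least certain steps

Total: 7 steps. Longest linear sequence: 6 steps (1, 2, 3, 5, 6, 7 from resorcinol); step 4 is a one-step branch.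

**Step 7 (key step, proposed new method).**
- What may go wrong: insufficient turnover, because the homoprenyl tail may not fit a pocket shaped for two methyl groups. Poor facial discrimination is also likely at first, since the parent enzymes never had to tell the two faces of C3'' apart. Water addition at the distal alkene and incomplete conversion from reverse dehydration are further possibilities. Evolution may not deliver all three selectivities in one variant.
- Fallback (known chemistry), from bis-ether 2, returning at target 15:
  - 2 is lithiated at C2 as in step 2 (aryllithium 4) and quenched with iodine to give 2-iodo-1,3-bis(methoxymethoxy)benzene F1.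
  - Purchased (R)-linalool is silylated (TESOTf, 2,6-lutidine) to (R)-linalool triethylsilyl ether F2. Its vinyl group is hydroborated selectively with 9-BBN-H to the B-alkyl-9-borabicyclononane F3.
  - B-alkyl Suzuki–Miyaura coupling of F3 with F1 (Pd(dppf)Cl2, aqueous Cs2CO3, THF/DMF) gives the side-chain arene F4.
  - F4 is acetylated at C4 by the lithiation–Weinreb sequence of step 3 to the acetophenone F5; its benzylic methylene is no longer allylic.
  - F5 is condensed with 11 as in step 5 to the fully protected chalcone F6, which is freed of its MOM and silyl groups with dilute HCl in methanol to give 15.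
  - The price is acid exposure of the finished carbinol and an enantiomeric purity limited by the purchased linalool.

**Step 3.**
- What may go wrong: competing deprotonation at the allylic C1'' methylene, which sits between two lithium-coordinating OMOM groups, would lead to alkene migration or acylation in the chain. Proton transfer from the acetyl group of the Weinreb amide to 7 would return 6.
- Fallback, from geranyl bromide 3, returning at acetophenone 9; it avoids the second lithiation altogether:
  - 3 is converted with Bu3SnLi into tributyl(geranyl)stannane F7.
  - Purchased 2,4-dihydroxyacetophenone is iodinated between its hydroxyls (I2, HIO3, aqueous EtOH) to 1-(2,4-dihydroxy-3-iodophenyl)ethanone F8.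
  - F8 is protected (MOMCl, i-Pr2NEt) to 1-[3-iodo-2,4-bis(methoxymethoxy)phenyl]ethanone F9.
  - Stille coupling of F9 with F7 (Pd(PPh3)4, CuI, CsF, DMF) gives 9, with the acetyl group in place from the start.

**Step 6.**
- What may go wrong: acid-promoted cyclisation of the 2'- or 4'-hydroxyl onto C3'' after protonation of the proximal alkene (chroman formation), addition of methanol or chloride to either alkene, and isomerisation of the 2'-hydroxychalcone to the flavanone.
- Fallback, from geranyl bromide 3 and 4-hydroxybenzaldehyde 10, returning at chalcone 14; it is free of protecting groups and never exposes a geranyl phenol to acid: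
  - Purchased 2,4-dihydroxyacetophenone is C-alkylated with 3 in aqueous KOH to 1-[3-geranyl-2,4-dihydroxyphenyl]ethanone F10. This direct reaction is typically inefficient and needs chromatographic separation from O- and C5-alkylated isomers.
  - F10 is condensed with unprotected 10 in concentrated ethanolic KOH to give 14.

## Further compounds

```
F1 | step 7 | 2-iodo-1,3-bis(methoxymethoxy)benzene | COCOc1cccc(OCOC)c1I
F2 | step 7 | (R)-linalool triethylsilyl ether, (3R)-3,7-dimethyl-3-(triethylsilyloxy)octa-1,6-diene | CC(C)=CCC[C@@](C)(O[Si](CC)(CC)CC)C=C
F3 | step 7 | 9-[(3S)-3,7-dimethyl-3-(triethylsilyloxy)oct-6-en-1-yl]-9-borabicyclo[3.3.1]nonane (same spatial arrangement as F2) | CC(C)=CCC[C@@](C)(O[Si](CC)(CC)CC)CCB1C2CCCC1CCC2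
F4 | step 7 | 2-[(3R)-3,7-dimethyl-3-(triethylsilyloxy)oct-6-en-1-yl]-1,3-bis(methoxymethoxy)benzene | CC(C)=CCC[C@@](C)(O[Si](CC)(CC)CC)CCc1c(OCOC)cccc1OCOC
F5 | step 7 | 1-{3-[(3R)-3,7-dimethyl-3-(triethylsilyloxy)oct-6-en-1-yl]-2,4-bis(methoxymethoxy)phenyl}ethanone | CC(C)=CCC[C@@](C)(O[Si](CC)(CC)CC)CCc1c(OCOC)ccc(C(C)=O)c1OCOC
F6 | step 7 | (E)-1-{3-[(3R)-3,7-dimethyl-3-(triethylsilyloxy)oct-6-en-1-yl]-2,4-bis(methoxymethoxy)phenyl}-3-[4-(methoxymethoxy)phenyl]prop-2-en-1-one | CC(C)=CCC[C@@](C)(O[Si](CC)(CC)CC)CCc1c(OCOC)ccc(C(=O)/C=C/c2ccc(OCOC)cc2)c1OCOC
F7 | step 3 | tributyl(geranyl)stannane, tributyl[(2E)-3,7-dimethylocta-2,6-dien-1-yl]stannane | CC(C)=CCC/C(C)=C/C[Sn](CCCC)(CCCC)CCCC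
F8 | step 3 | 1-(2,4-dihydroxy-3-iodophenyl)ethanone | CC(=O)c1ccc(O)c(I)c1O
F9 | step 3 | 1-[3-iodo-2,4-bis(methoxymethoxy)phenyl]ethanone | CC(=O)c1ccc(OCOC)c(I)c1OCOC
F10 | step 6 | 1-[3-geranyl-2,4-dihydroxyphenyl]ethanone | CC(C)=CCC/C(C)=C/Cc1c(O)ccc(C(C)=O)c1O
A1 | alternative 1 | 1-methoxy-1,3-bis(trimethylsilyloxy)buta-1,3-diene carrying at C2 the (3R)-3,7-dimethyl-3-(triethylsilyloxy)oct-6-en-1-yl chain | C=C(O[Si](C)(C)C)C(CC[C@](C)(O[Si](CC)(CC)CC)CCC=C(C)C)=C(OC)O[Si](C)(C)C
A2 | alternative 1 | (E)-1-[4-(tert-butyldimethylsilyloxy)phenyl]pent-1-en-4-yn-3-one | C#CC(=O)/C=C/c1ccc(O[Si](C)(C)C(C)(C)C)cc1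
A3 | alternative 1 | bis-silyl-protected target with free 2'- and 4'-hydroxyls, (R) at C3'' | CC(C)=CCC[C@@](C)(O[Si](CC)(CC)CC)CCc1c(O)ccc(C(=O)/C=C/c2ccc(O[Si](C)(C)C(C)(C)C)cc2)c1O
A4 | alternative 2 | (R)-sulcatyl 2,4,6-triisopropylbenzoate, (2R)-6-methylhept-5-en-2-yl 2,4,6-tri(propan-2-yl)benzoate | CC(C)=CCC[C@@H](C)OC(=O)c1c(C(C)C)cc(C(C)C)cc1C(C)C
A5 | alternative 2 | 2-{2-[2,6-bis(methoxymethoxy)phenyl]ethyl}-5,5-dimethyl-1,3,2-dioxaborinane | COCOc1cccc(OCOC)c1CCB1OCC(C)(C)CO1
A6 | alternative 2 | 2-{(3S)-1-[2,6-bis(methoxymethoxy)phenyl]-3,7-dimethyloct-6-en-3-yl}-5,5-dimethyl-1,3,2-dioxaborinane | CC(C)=CCC[C@@](C)(B1OCC(C)(C)CO1)CCc1c(OCOC)cccc1OCOC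
A7 | alternative 3 | O-triethylsilyl-(R)-linalool | CC(C)=CCC[C@@](C)(O[Si](CC)(CC)CC)C=C
A8 | alternative 3 | 9-[(3S)-3,7-dimethyl-3-(triethylsilyloxy)oct-6-en-1-yl]-9-borabicyclo[3.3.1]nonane | CC(C)=CCC[C@@](C)(O[Si](CC)(CC)CC)CCB1C2CCCC1CCC2
A9 | alternative 3 | (E)-1-[3-iodo-2,4-bis(methoxymethoxy)phenyl]-3-[4-(methoxymethoxy)phenyl]prop-2-en-1-one | COCOc1ccc(/C=C/C(=O)c2ccc(OCOC)c(I)c2OCOC)cc1
A10 | alternative 3 | fully protected target, (R) at C3'' | CC(C)=CCC[C@@](C)(O[Si](CC)(CC)CC)CCc1c(OCOC)ccc(C(=O)/C=C/c2ccc(OCOC)cc2)c1OCOC
```
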